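**Retrosynthetic overview**

1. 27 ⇐ 26 ⇐ 24: the 3-hydroxybenzoyl group is put on C3 of the bicyclic ethyl enol ether 24 last; one hydrolysis then frees the enol and the phenol.
2. 24 ⇐ 20 (key step): the ring C1–C2–C3–C4–C5–C9 is a cyclohexane-1,3,5-trione, a formal ketene trimer whose C9 ketone lies between the quaternary bridgeheads C1 and C5. C2–C3–C4–C5 can therefore be carried as a 3-ethoxycyclobutenone (masked ketene dimer) and C1–C9 as an ester enolate, and the four-membered ring grows by two atoms into the six-membered one.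
3. 20 ⇐ 17 (dialkylketene + ethoxyethyne, [2+2]); 17 ⇐ 15 + dianion of 2 (C5–C6 bond); 15 ⇐ 5 by functional-group changes at both chain ends.
4. 5 ⇐ 3: the C7/C8 stereodiad comes from an enantioselective Ireland–Claisen rearrangement of geranyl 5-methylhex-4-enoate.
5. Ring order: cyclobutenone (step 11); in step 12 a transient cyclohexane (aldol) and cyclooctadiene (ring opening), then both six-membered rings of the bicyclo[3.3.1]nonane in one bond formation.

Key step: step 12

Remark: target numbering is used for all intermediates (C1, C5 bridgeheads; C2, C3, C4 the dione bridge; C9 bridging ketone; C6 methylene; C7 CH bearing prenyl; C8 quaternary carbon with methyl and homoprenyl); prenyl = 3-methylbut-2-en-1-yl, homoprenyl = 4-methylpent-3-en-1-yl.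
Assumption: the (4S,5S)-bromoborane of step 2 is taken as the enantiomer that leads to (2S,3R)-5; if the sense of induction is the opposite, the (4R,5R) reagent is used and nothing else changes.
Remark: 27 is written as the given enol tautomer (C2 ketone, C4 enol); the enol forms of the 2-acyl-1,3-dione interconvert.

**Route**

Step 1
Reactants: 1 geraniol; 2 5-methylhex-4-enoic acid
Product: 3 geranyl 5-methylhex-4-enoate
Conditions: DCC, DMAP (cat.), CH2Cl2, 0 → 25 °C
Reagents that add atoms: none
Why: Steglich esterification of an unhindered primary allylic alcohol; no stereocentre is formed and the E geometry of the geranyl unit, which later encodes the C8 configuration, is untouched.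

Step 2
Reactants: 3 geranyl 5-methylhex-4-enoate
Product: 5 (2S,3R)-3-methyl-2-prenyl-3-homoprenylpent-4-enoic acid, via O-boryl ketene acetal 4 (not isolated)
Conditions: (4S,5S)-2-bromo-1,3-bis(4-methylphenylsulfonyl)-4,5-diphenyl-1,3,2-diazaborolidine (1.1 equiv), iPr2NEt, CH2Cl2, −78 → 4 °C; aqueous work-up
Reagents that add atoms: none
Why: Enantioselective boron-mediated Ireland–Claisen rearrangement, in which soft enolisation should give the ketene acetal with prenyl cis to O–B, the chair transition state with the E-geranyl unit then places prenyl and homoprenyl pseudo-equatorial (C7–H anti to C8–CH3, the relative configuration of the target), and the C2-symmetric sulfonamide ligand selects the enolate face and so the absolute configuration of both centres.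

Step 3
Reactants: 5 (2S,3R)-acid
Product: 6 (2S,3R)-3-methyl-2-prenyl-3-homoprenylpent-4-en-1-ol
Conditions: LiAlH4, THF, 0 → 25 °C
Reagents that add atoms: none
Why: Hydride reduction of the carboxylic acid to the primary alcohol (future C6); the α-stereocentre is not enolised under these conditions.

Step 4
Reactants: 6 (2S,3R)-alcohol
Product: 7 (3R,4S)-5-chloro-3-methyl-4-prenyl-3-homoprenylpent-1-ene
Conditions: PPh3, N-chlorosuccinimide, CH2Cl2, 0 → 25 °C
Reagents that add atoms: N-chlorosuccinimide, O=C1CCC(=O)N1Cl
Why: Appel-type chlorination (SN2 at the primary carbon); the chloride is a latent electrophile that should survive hydroboration, oxidation and the enolate of step 8, because four-membered ring closure by chloride displacement is slow.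

Step 5
Reactants: 7 chloride
Product: 9 (3R,4S)-5-chloro-3-methyl-4-prenyl-3-homoprenylpentan-1-ol, via B-alkyl-9-borabicyclononane 8 (not isolated)
Conditions: 9-borabicyclo[3.3.1]nonane, THF, 0 → 40 °C; then NaOH, H2O2, 0 → 25 °C
Reagents that add atoms: hydrogen peroxide, OO
Why: Anti-Markovnikov hydroboration–oxidation; the bulky borane should take the monosubstituted vinyl group and leave the two trisubstituted alkenes alone.

Step 6
Reactants: 9 chloro alcohol
Product: 11 (3R,4S)-5-chloro-3-methyl-4-prenyl-3-homoprenylpentanoic acid, via aldehyde 10 (not isolated)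
Conditions: TEMPO (cat.), PhI(OAc)2, MeCN/H2O (pH 7 buffer), 25 °C
Reagents that add atoms: water, O
Why: Nitroxyl-catalysed oxidation of the primary alcohol through the aldehyde hydrate to the acid; the alkenes and the alkyl chloride are inert to the oxoammonium oxidant.

Step 7
Reactants: 11 chloro acid
Product: 12 methyl (3R,4S)-5-chloro-3-methyl-4-prenyl-3-homoprenylpentanoate
Conditions: Me3SiCHN2, MeOH/toluene, 0 → 25 °C
Reagents that add atoms: trimethylsilyldiazomethane, C[Si](C)(C)C=[N+]=[N-]
Why: Esterification with a diazoalkane under non-basic conditions, so that no carboxylate is formed that could lactonise onto the chloromethyl group.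

Step 8
Reactants: 12 methyl ester
Product: 14 methyl (3R,4S)-5-chloro-3-methyl-2,4-diprenyl-3-homoprenylpentanoate (both C1 epimers), via lithium enolate 13 (not isolated)
Conditions: LiN(iPr)2, THF, −78 °C; then 1-bromo-3-methylbut-2-ene, DMPU, −78 → −20 °C
Reagents that add atoms: 1-bromo-3-methylbut-2-ene, CC(C)=CCBr
Why: Ester enolate alkylation (SN2 at the allylic bromide) at the only enolisable position; the new C1 centre is formed as a mixture, which does not matter because C1 is trigonal again in step 12.

Step 9
Reactants: 14 chloro ester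
Product: 15 methyl (3R,4S)-5-iodo-3-methyl-2,4-diprenyl-3-homoprenylpentanoate
Conditions: NaI, butan-2-one, reflux
Reagents that add atoms: sodium iodide, [Na+].[I-]
Why: Finkelstein halide exchange driven by precipitation of NaCl; it unmasks the electrophile for the C5–C6 bond.

Step 10
Reactants: 15 iodo ester; 2 5-methylhex-4-enoic acid
Product: 17 (4R,5S)-7-methoxy-5-methyl-2,4,6-triprenyl-5-homoprenyl-7-oxoheptanoic acid (epimers at C1 and C5), via dilithium enediolate 16 (not isolated)
Conditions: 2 (1.5 equiv), LiN(iPr)2 (3.0 equiv), THF/DMPU, 0 °C; then 15, 0 → 25 °C; aq. HCl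
Reagents that add atoms: none
Why: Alkylation of a carboxylic acid dianion (SN2) builds the C5–C6 bond and delivers directly the free acid needed for ketene formation, while the hindered methyl ester at the other chain end should stay intact.

Step 11
Reactants: 17 acid ester
Product: 20 methyl (3S,4R)-5-[2-ethoxy-4-oxo-1-prenylcyclobut-2-en-1-yl]-3-methyl-2,4-diprenyl-3-homoprenylpentanoate, via acid chloride 18 (not isolated), via ketene 19 (not isolated)
Conditions: (COCl)2, DMF (cat.), CH2Cl2, 0 → 25 °C; evaporate; then ethoxyethyne (5 equiv), Et3N, Et2O, 25 °C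
Reagents that add atoms: ethoxyethyne, CCOC#C
Why: Dehydrochlorination to the dialkylketene and regioselective [2+2] cycloaddition with the ynol ether (nucleophilic alkyne CH to the ketene carbonyl carbon) gives the 4,4-disubstituted 3-ethoxycyclobutenone; the excess of the reactive alkyne at room temperature should outrun the intramolecular ketene–alkene cycloaddition with the C7-prenyl group, which normally needs heating.

Step 12
Reactants: 20 cyclobutenone ester
Product: 24 (1R,5S,7R,8S)-4-ethoxy-8-methyl-1,5,7-triprenyl-8-homoprenylbicyclo[3.3.1]non-3-ene-2,9-dione, via potassium ester enolate 21 (not isolated), via cyclobutenolate 22 (not isolated), via cyclooctadienolate 23 (not isolated)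
Conditions: KN(SiMe3)2 (1.1 equiv), THF (0.01 M), −78 → 25 °C; AcOH
Reagents that add atoms: none
Why: Proposed new method: KN(SiMe3)2 removes the only acidic proton (C1–H), the ester enolate 21 adds to the strained, non-enolisable cyclobutenone carbonyl C2 (six-membered aldol ring, 6-exo-trig) to give cyclobutenolate 22, the alkoxide then drives the conrotatory 4π opening of the C2–C5 bond (oxygen rotating outward) to the eight-membered dienolate 23, and its γ-carbon C5 attacks the ester carbon C9 across the ring with loss of methoxide, so that the four-membered ring C2–C3–C4–C5 takes up C1 and C9 and becomes the six-membered ring C1–C2–C3–C4–C5–C9. The closest known reactions are the alkoxide-accelerated ring opening of 1,2-adducts of cyclobutenones and squarates followed by transannular carbonyl addition, the base-mediated C–C-cleaving annulations of cyclobutenones with carbon acids, and the alkoxide-catalysed conversion of ketene dimers (cyclobutane-1,3-diones) into cyclohexane-1,3,5-triones through ester enolates; the intramolecular variant that ends in a bridged trione is not known. The dione ring closes by a transannular 6-exo-trig acyl substitution, and the same C5–C9 bond closes the carbocycle C1–C8–C7–C6–C5–C9, also as a six-membered ring. C1 is set in the aldol step, for which the chair with C7-prenyl and C8-homoprenyl equatorial, C8-methyl axial, the solvated enolate terminus equatorial and the C1-prenyl group axial (anti to the axial methyl) is expected, and C5 then follows without choice because C9 can bridge C1 and C5 on one face of the eight-membered ring only; both C5 epimers of 20 converge because C5 is trigonal in 23. The step needs carbonyl (1,2) rather than conjugate addition to the vinylogous ester, which the hard potassium ester enolate and the ring strain of the ketone should secure, and γ- rather than α- or O-acylation of 23, which the ring geometry secures since only C5 can reach C9. Release of the cyclobutene strain makes the ring opening irreversible, and the flanking quaternary carbons shield the new C9 ketone from the expelled methoxide.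

Step 13
Reactants: 24 bicyclic ethyl enol ether
Product: 26 (1S,5S,7R,8S)-3-(3-acetoxybenzoyl)-4-ethoxy-8-methyl-1,5,7-triprenyl-8-homoprenylbicyclo[3.3.1]non-3-ene-2,9-dione, via vinyllithium 25 (not isolated)
Conditions: lithium 2,2,6,6-tetramethylpiperidide (1.3 equiv), THF, −78 °C; then 3-acetoxybenzoyl chloride (1.5 equiv), −78 → −40 °C
Reagents that add atoms: 3-acetoxybenzoyl chloride, CC(=O)Oc1cccc(c1)C(Cl)=O
Why: Vinylic deprotonation at C3 of the vinylogous ester (the only acidic C–H, both bridgeheads being quaternary) and C-acylation of the vinyllithium by the acid chloride, a known way to acylate O-alkyl enol ethers of bicyclo[3.3.1]nonane-2,4,9-triones; no stereocentre is touched.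

Step 14
Reactants: 26 aroylated enol ether
Product: 27 (1S,5S,7R,8S)-4-hydroxy-3-(3-hydroxybenzoyl)-8-methyl-1,5,7-triprenyl-8-homoprenylbicyclo[3.3.1]non-3-ene-2,9-dione (target)
Conditions: LiOH, 1,4-dioxane/H2O, 90 °C; then 1 M HCl
Reagents that add atoms: lithium hydroxide, [Li+].[OH-]
Why: Addition–elimination of hydroxide at C4 of the doubly activated vinylogous ester frees the enolised β-triketone and the same base saponifies the aryl acetate; C1, C5 and C8 are quaternary and C7 is not enolisable, so no stereocentre is at risk.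

**Compound list**

1 | geraniol | CC(C)=CCC/C(C)=C/CO | starting material
2 | 5-methylhex-4-enoic acid | CC(C)=CCCC(=O)O | starting material
3 | geranyl 5-methylhex-4-enoate | CC(C)=CCC/C(C)=C/COC(=O)CCC=C(C)C | intermediate
4 | O-boryl ketene acetal of 3 (prenyl cis to O–B, (4S,5S)-diazaborolidinyl) | CC(C)=CCC/C(C)=C/CO/C(OB1N(S(=O)(=O)c2ccc(C)cc2)[C@@H](c2ccccc2)[C@H](c2ccccc2)N1S(=O)(=O)c1ccc(C)cc1)=C/CC=C(C)C | intermediate (not isolated)
5 | (2S,3R)-3-methyl-2-prenyl-3-homoprenylpent-4-enoic acid | CC(C)=CCC[C@@](C=C)(C)[C@H](CC=C(C)C)C(=O)O | intermediate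
6 | (2S,3R)-3-methyl-2-prenyl-3-homoprenylpent-4-en-1-ol | CC(C)=CCC[C@@](C=C)(C)[C@H](CC=C(C)C)CO | intermediate
7 | (3R,4S)-5-chloro-3-methyl-4-prenyl-3-homoprenylpent-1-ene | CC(C)=CCC[C@@](C=C)(C)[C@H](CC=C(C)C)CCl | intermediate
8 | B-alkyl-9-borabicyclo[3.3.1]nonane from 7 | CC(C)=CCC[C@@](CCB1C2CCCC1CCC2)(C)[C@H](CC=C(C)C)CCl | intermediate (not isolated)
9 | (3R,4S)-5-chloro-3-methyl-4-prenyl-3-homoprenylpentan-1-ol | CC(C)=CCC[C@@](CCO)(C)[C@H](CC=C(C)C)CCl | intermediate
10 | (3R,4S)-5-chloro-3-methyl-4-prenyl-3-homoprenylpentanal | CC(C)=CCC[C@@](CC=O)(C)[C@H](CC=C(C)C)CCl | intermediate (not isolated)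
11 | (3R,4S)-5-chloro-3-methyl-4-prenyl-3-homoprenylpentanoic acid | CC(C)=CCC[C@@](CC(=O)O)(C)[C@H](CC=C(C)C)CCl | intermediate
12 | methyl (3R,4S)-5-chloro-3-methyl-4-prenyl-3-homoprenylpentanoate | CC(C)=CCC[C@@](CC(=O)OC)(C)[C@H](CC=C(C)C)CCl | intermediate
13 | lithium enolate of 12 | CC(C)=CCC[C@@](C=C([O-])OC)(C)[C@H](CC=C(C)C)CCl.[Li+] | intermediate (not isolated)
14 | methyl (3R,4S)-5-chloro-3-methyl-2,4-diprenyl-3-homoprenylpentanoate (C1 epimers) | CC(C)=CCC[C@@](C(CC=C(C)C)C(=O)OC)(C)[C@H](CC=C(C)C)CCl | intermediate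
15 | methyl (3R,4S)-5-iodo-3-methyl-2,4-diprenyl-3-homoprenylpentanoate (C1 epimers) | CC(C)=CCC[C@@](C(CC=C(C)C)C(=O)OC)(C)[C@H](CC=C(C)C)CI | intermediate
16 | dilithium enediolate of 2 | CC(C)=CCC=C([O-])[O-].[Li+].[Li+] | intermediate (not isolated)
17 | (4R,5S)-7-methoxy-5-methyl-2,4,6-triprenyl-5-homoprenyl-7-oxoheptanoic acid (C1 and C5 epimers) | CC(C)=CCC[C@@](C(CC=C(C)C)C(=O)OC)(C)[C@H](CC=C(C)C)CC(CC=C(C)C)C(=O)O | intermediate
18 | methyl (3S,4R)-7-chloro-3-methyl-2,4,6-triprenyl-3-homoprenyl-7-oxoheptanoate (acid chloride of 17) | CC(C)=CCC[C@@](C(CC=C(C)C)C(=O)OC)(C)[C@H](CC=C(C)C)CC(CC=C(C)C)C(=O)Cl | intermediate (not isolated)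
19 | methyl (3S,4R)-3-methyl-2,4,6-triprenyl-3-homoprenyl-7-oxohept-6-enoate (ketene) | CC(C)=CCC[C@@](C(CC=C(C)C)C(=O)OC)(C)[C@H](CC=C(C)C)CC(CC=C(C)C)=C=O | intermediate (not isolated)
20 | methyl (3S,4R)-5-[2-ethoxy-4-oxo-1-prenylcyclobut-2-en-1-yl]-3-methyl-2,4-diprenyl-3-homoprenylpentanoate (epimers at C1 and at the ring carbon C5) | CC(C)=CCC[C@@](C(CC=C(C)C)C(=O)OC)(C)[C@H](CC=C(C)C)CC1(CC=C(C)C)C(=O)C=C1OCC | intermediate
21 | potassium ester enolate of 20 | CC(C)=CCC[C@@](C(CC=C(C)C)=C([O-])OC)(C)[C@H](CC=C(C)C)CC1(CC=C(C)C)C(=O)C=C1OCC.[K+] | intermediate (not isolated)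
22 | potassium 8-ethoxy-2-(methoxycarbonyl)-3-methyl-2,4,6-triprenyl-3-homoprenylbicyclo[4.2.0]oct-7-en-1-olate (aldolate) | CC(C)=CCC[C@@]1(C)[C@H](CC=C(C)C)CC2(CC=C(C)C)C(OCC)=CC2([O-])[C@]1(CC=C(C)C)C(=O)OC.[K+] | intermediate (not isolated)
23 | potassium 3-ethoxy-8-(methoxycarbonyl)-7-methyl-4,6,8-triprenyl-7-homoprenylcycloocta-1,3-dien-1-olate | CC(C)=CCC[C@@]1(C)[C@H](CC=C(C)C)CC(CC=C(C)C)=C(OCC)C=C([O-])[C@]1(CC=C(C)C)C(=O)OC.[K+] | intermediate (not isolated)
24 | (1R,5S,7R,8S)-4-ethoxy-8-methyl-1,5,7-triprenyl-8-homoprenylbicyclo[3.3.1]non-3-ene-2,9-dione | CC(C)=CCC[C@@]1(C)[C@H](CC=C(C)C)C[C@]2(CC=C(C)C)C(=O)[C@@]1(CC=C(C)C)C(=O)C=C2OCC | intermediate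
25 | 3-lithio derivative of 24 | CC(C)=CCC[C@@]1(C)[C@H](CC=C(C)C)C[C@]2(CC=C(C)C)C(=O)[C@@]1(CC=C(C)C)C(=O)C([Li])=C2OCC | intermediate (not isolated)
26 | (1S,5S,7R,8S)-3-(3-acetoxybenzoyl)-4-ethoxy-8-methyl-1,5,7-triprenyl-8-homoprenylbicyclo[3.3.1]non-3-ene-2,9-dione | CC(C)=CCC[C@@]1(C)[C@H](CC=C(C)C)C[C@]2(CC=C(C)C)C(=O)[C@@]1(CC=C(C)C)C(=O)C(C(=O)c1cccc(OC(C)=O)c1)=C2OCC | intermediate
27 | (1S,5S,7R,8S)-4-hydroxy-3-(3-hydroxybenzoyl)-8-methyl-1,5,7-triprenyl-8-homoprenylbicyclo[3.3.1]non-3-ene-2,9-dione | CC(C)=CCC[C@@]1(C)[C@H](CC=C(C)C)C[C@]2(CC=C(C)C)C(=O)[C@@]1(CC=C(C)C)C(=O)C(C(=O)c1cccc(O)c1)=C2O | target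

**Step count and risks**

Total step count: 14. Longest linear sequence: 14 steps (1 → 27).

Steps most likely to fail:

1. Step 12 (proposed new method). The aldol addition may take place on the other face of the enolate and set C1 wrongly, which would end in the C7-endo diastereomer. The enolate may also add in conjugate fashion at the ethoxy-bearing carbon. The sequence may stall at the eight-membered ring if transannular acylation of the hindered ester is slow or reverts by methoxide attack. Fallback (known chemistry, carbocycle first, dione bridge second), from 11 back to 24: the acid 11 would be treated with 4-methylpent-3-enyllithium (2.2 equiv) to give the ketone F1. NaI/KN(SiMe3)2 would then close the carbocycle by intramolecular enolate alkylation at the chloromethyl carbon (six-membered ring favoured over four) to the cyclohexanone F2. Kinetic enolate formation at the remaining α-methylene and alkylation with prenyl bromide would give the 2,6-diprenyl ketone F3, and Et3N/tBuMe2SiOTf the silyl enol ether F4. Effenberger cyclisation with malonyl dichloride (then KOH, BnEt3NCl) would close the 2,4-dione bridge to the bicyclic trione F5. O-Ethylation (HC(OEt)3, TsOH, EtOH) would return 24 together with its regioisomeric enol ether F6, and both lead to 27 through steps 13 and 14.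

2. Step 10. SN2 displacement at the β-branched iodide next to the quaternary centre may be slow, so that E2 elimination and proton transfer to the ester (followed by four-membered ring closure) compete. Fallback (olefination in place of alkylation), from 15 back to 17: mild Kornblum oxidation (DMSO, NaHCO3) would give the aldehyde F7. Horner–Wadsworth–Emmons olefination with 2-(trimethylsilyl)ethyl 2-(diethoxyphosphoryl)-5-methylhex-4-enoate (NaH, THF) would give the trisubstituted enoate F8 (either alkene isomer serves). Conjugate reduction with [CuH(PPh3)]6 would give the saturated silylethyl ester F9, and Bu4NF would release the acid 17.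

3. Step 2. Soft enolisation by the bulky chiral bromoborane may be incomplete or give the wrong ketene acetal geometry, and the [3,3] shift onto the trisubstituted terminus may be sluggish; either would erode diastereo- and enantioselectivity. Fallback (resolution in place of asymmetric induction), from 3 back to 5: the ester 3 would be rearranged without chiral reagent (LiN(iPr)2, THF/DMPU, Me3SiCl, −78 → 25 °C) through the Z-configured silyl ketene acetal F10 and the same chair to the racemic acid F11 of the same relative configuration. F11 would be resolved by crystallisation of the salt of the wanted enantiomer with 1-phenylethylamine, the ammonium carboxylate F12 (using the amine enantiomer whose salt with 5 crystallises better), and acidification would return 5.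

**Further compounds**

F1 | step 12 | (4S,5R)-4-(chloromethyl)-2,5,11-trimethyl-5-homoprenyl-dodeca-2,10-dien-7-one (ketone from 11) | CC(C)=CCC[C@@](CC(=O)CCC=C(C)C)(C)[C@H](CC=C(C)C)CCl
F2 | step 12 | (3R,4R)-3-methyl-4,6-diprenyl-3-homoprenylcyclohexan-1-one | CC(C)=CCC[C@@]1(C)[C@H](CC=C(C)C)CC(CC=C(C)C)C(=O)C1
F3 | step 12 | (3S,4R)-3-methyl-2,4,6-triprenyl-3-homoprenylcyclohexan-1-one | CC(C)=CCC[C@@]1(C)[C@H](CC=C(C)C)CC(CC=C(C)C)C(=O)C1CC=C(C)C
F4 | step 12 | tert-butyldimethylsilyl enol ether of F3 (double bond C9=C5) | CC(C)=CCC[C@@]1(C)[C@H](CC=C(C)C)CC(CC=C(C)C)=C(O[Si](C)(C)C(C)(C)C)C1CC=C(C)C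
F5 | step 12 | 4-hydroxy-8-methyl-1,5,7-triprenyl-8-homoprenylbicyclo[3.3.1]non-3-ene-2,9-dione (configuration as in 24) | CC(C)=CCC[C@@]1(C)[C@H](CC=C(C)C)C[C@]2(CC=C(C)C)C(=O)[C@@]1(CC=C(C)C)C(=O)C=C2O
F6 | step 12 | 2-ethoxy-8-methyl-1,5,7-triprenyl-8-homoprenylbicyclo[3.3.1]non-2-ene-4,9-dione (regioisomer of 24) | CC(C)=CCC[C@@]1(C)[C@H](CC=C(C)C)C[C@]2(CC=C(C)C)C(=O)[C@@]1(CC=C(C)C)C(OCC)=CC2=O
F7 | step 10 | methyl (3S,4S)-4-formyl-3-methyl-2-prenyl-3-homoprenyl-7-methyloct-6-enoate (aldehyde from 15) | CC(C)=CCC[C@@](C(CC=C(C)C)C(=O)OC)(C)[C@H](CC=C(C)C)C=O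
F8 | step 10 | 7-methyl 1-[2-(trimethylsilyl)ethyl] (4R,5S)-5-methyl-2,4,6-triprenyl-5-homoprenylhept-2-enedioate | CC(C)=CCC[C@@](C(CC=C(C)C)C(=O)OC)(C)[C@H](CC=C(C)C)C=C(CC=C(C)C)C(=O)OCC[Si](C)(C)C
F9 | step 10 | 7-methyl 1-[2-(trimethylsilyl)ethyl] (4R,5S)-5-methyl-2,4,6-triprenyl-5-homoprenylheptanedioate | CC(C)=CCC[C@@](C(CC=C(C)C)C(=O)OC)(C)[C@H](CC=C(C)C)CC(CC=C(C)C)C(=O)OCC[Si](C)(C)C
F10 | step 2 | (Z)-trimethylsilyl ketene acetal of 3 (prenyl cis to O–Si) | CC(C)=CCC/C(C)=C/CO/C(O[Si](C)(C)C)=C/CC=C(C)C
F11 | step 2 | racemic (2S*,3R*)-3-methyl-2-prenyl-3-homoprenylpent-4-enoic acid | CC(C)=CCC[C@@](C=C)(C)[C@H](CC=C(C)C)C(=O)O.CC(C)=CCC[C@](C=C)(C)[C@@H](CC=C(C)C)C(=O)O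
F12 | step 2 | 1-phenylethanaminium (2S,3R)-3-methyl-2-prenyl-3-homoprenylpent-4-enoate (one amine enantiomer, drawn without its configuration) | CC(C)=CCC[C@@](C=C)(C)[C@H](CC=C(C)C)C(=O)[O-].CC([NH3+])c1ccccc1
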